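**Plan**

- Retrosynthetic cuts, in order: the O–Si bond on the chromenol; the C2–O(auxiliary) bond of a C2 acetal; then ring C (the dihydropyran) in one operation at C4a–C4, C4–C3 and O1–C2. This gives 2,6-dihydroxy-4-methoxybenzaldehyde, formaldehyde (C4) and an (E)-2-arylvinyl ether (C2–C3 plus the chromene unit).
- The enol ether is cut at O–C(vinyl) and at the vinyl C=C back to a chromene-8-carbaldehyde; the dimethylpyran ring is cut at O–CMe2 and at aryl–C4 back to 2,4-dihydroxybenzaldehyde.
- Forward order: the dimethylpyran ring is closed on ring B first (propargyl ether Claisen cascade), the two-carbon enol ether arm is added, and ring C is closed last by a three-component Knoevenagel/hetero-Diels–Alder reaction with ring A and formaldehyde.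
- Enabling feature: ring A is a formylphloroglucinol monomethyl ether. With the C8 formyl group between O1 and the 7-OH it is, before closure, a C2v-symmetric vinylogous acid with two equivalent free ortho carbons. Formaldehyde condenses at either one (the future C4a) to an ortho-quinone methide C4=C4a–C8a=O1, and C4 and C2 of the target are plain CH2 groups.
- Stereochemistry: the only stereocentre, C3, is set in the cycloaddition by a (1R,2S)-2-phenylcyclohexyl group on the enol ether oxygen. That C2–O bond is not in the target and is cut by silane reduction in step 8.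

Key step: step 7

Assumption: the sense of induction is taken from the s-trans enol ether model with approach anti to the phenyl ring, which predicts 3R from the (1R,2S)-alcohol; if the opposite sense were found, the (1S,2R)-alcohol would be used with no other change.

**Route**

Step 1
Reactants: 1 2,4-dihydroxybenzaldehyde
Product: 2 2-hydroxy-4-(triisopropylsilyloxy)benzaldehyde
Conditions: iPr3SiCl (1.05 equiv), imidazole, CH2Cl2, 0 °C to rt
Reagents that add atoms: triisopropylsilyl chloride CC(C)[Si](Cl)(C(C)C)C(C)C
Why: Regioselective O-silylation, because the 4-OH is free and the more acidic one while the 2-OH is held in a hydrogen bond to the formyl group, so one equivalent of the bulky chloride should silylate O4 only.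

Step 2
Reactants: 2 2-hydroxy-4-(triisopropylsilyloxy)benzaldehyde
Product: 3 2-[(2-methylbut-3-yn-2-yl)oxy]-4-(triisopropylsilyloxy)benzaldehyde
Conditions: 3-chloro-3-methylbut-1-yne, DBU, CuCl2·2H2O (1 mol %), MeCN, 0 °C to rt
Reagents that add atoms: 3-chloro-3-methylbut-1-yne CC(C)(Cl)C#C
Why: Copper-catalysed propargylic etherification of the remaining chelated phenol with the tertiary propargylic chloride, under conditions mild enough to leave the aryl silyl ether and the aldehyde intact.

Step 3
Reactants: 3 2-[(2-methylbut-3-yn-2-yl)oxy]-4-(triisopropylsilyloxy)benzaldehyde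
Product: 5 2,2-dimethyl-5-(triisopropylsilyloxy)-2H-chromene-8-carbaldehyde, via ortho-allenylphenol 4 (not isolated)
Conditions: PhNEt2, 180 °C
Reagents that add atoms: none
Why: Aromatic propargyl Claisen rearrangement to the only free ortho carbon, tautomerisation to allenylphenol 4, 1,5-hydrogen shift and 6π-oxa-electrocyclisation should give the 2,2-dimethyl-2H-chromene with the pyran oxygen next to the formyl-bearing carbon, as the 8-yl linkage requires.

Step 4
Reactants: 5 2,2-dimethyl-5-(triisopropylsilyloxy)-2H-chromene-8-carbaldehyde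
Product: 6 8-[(E)-2-iodoethenyl]-2,2-dimethyl-5-(triisopropylsilyloxy)-2H-chromene
Conditions: CHI3, CrCl2, THF/1,4-dioxane (1:6), 0 °C to rt, dark
Reagents that add atoms: iodoform IC(I)I
Why: Takai olefination, in which the geminal dichromium species from CHI3 and CrCl2 adds to the aryl aldehyde and eliminates to the E vinyl iodide, leaving the chromene alkene and the silyl ether untouched.

Step 5
Reactants: 6 8-[(E)-2-iodoethenyl]-2,2-dimethyl-5-(triisopropylsilyloxy)-2H-chromene; 7 (1R,2S)-2-phenylcyclohexan-1-ol
Product: 8 2,2-dimethyl-8-[(E)-2-{[(1R,2S)-2-phenylcyclohexyl]oxy}ethenyl]-5-(triisopropylsilyloxy)-2H-chromene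
Conditions: CuI (10 mol %), 3,4,7,8-tetramethyl-1,10-phenanthroline (20 mol %), Cs2CO3, toluene, 80 °C; chromatography on Et3N-deactivated silica
Reagents that add atoms: none
Why: Copper-catalysed Ullmann-type C–O cross-coupling of a vinyl iodide with an alcohol proceeds with retention of alkene geometry, so the E enol ether carrying the chiral controller should be obtained stereodefined.

Step 6
Reactants: 9 2,4,6-trihydroxybenzaldehyde
Product: 10 2,6-dihydroxy-4-methoxybenzaldehyde
Conditions: Me2SO4 (1.0 equiv), K2CO3 (1.0 equiv), acetone, 0 °C to rt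
Reagents that add atoms: dimethyl sulfate COS(=O)(=O)OC
Why: Selective Williamson-type mono-O-methylation, because the 4-OH para to the formyl group is the only hydroxyl not hydrogen-bonded and the most acidic, so one equivalent of base and of methylating agent should leave the two chelated ortho hydroxyls free.

Step 7
Reactants: 8 2,2-dimethyl-8-[(E)-2-{[(1R,2S)-2-phenylcyclohexyl]oxy}ethenyl]-5-(triisopropylsilyloxy)-2H-chromene; 10 2,6-dihydroxy-4-methoxybenzaldehyde; 11 formaldehyde (charged as paraformaldehyde)
Product: 13 (2S,3R)-3-[2,2-dimethyl-5-(triisopropylsilyloxy)-2H-chromen-8-yl]-7-hydroxy-5-methoxy-2-{[(1R,2S)-2-phenylcyclohexyl]oxy}-3,4-dihydro-2H-chromene-8-carbaldehyde, via ortho-quinone methide 12 (not isolated)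
Conditions: (CH2O)n (1.3 equiv), 10 (1.3 equiv), piperidinium acetate (20 mol %), 4 Å MS, MeCN, 45 °C
Reagents that add atoms: none
Why: Piperidinium acetate condenses formaldehyde with 10 at C3 (Mannich/Knoevenagel type, ring A acting as a vinylogous 1,3-dicarbonyl acid) and the adduct eliminates to quinone methide 12, whose O=C–C=CH2 unit is an electron-poor 1-oxadiene that adds the electron-rich enol ether 8 in an inverse-electron-demand hetero-Diels–Alder reaction. The closest known reaction types are the three-component domino Knoevenagel/hetero-Diels–Alder reaction of 1,3-dicarbonyl compounds and acylphloroglucinols with aldehydes and alkenes or enol ethers, and the diastereoselective cycloaddition of ortho-quinone methides with enol ethers of chiral alcohols. The dihydropyran ring closes by an intermolecular [4+2] cycloaddition (not by an exo or endo cyclisation), C4a–C4 coming from the condensation and C4–C3 and O1–C2 from the cycloaddition. C3 is controlled by the auxiliary: in the s-trans enol ether the phenyl ring on the cyclohexane covers one face, the methylene of 12 bonds to the aryl-bearing carbon on the open face and gives 3R, while C2 follows as 2S (trans) from suprafacial addition to the E alkene and is erased in step 8, so that endo/exo selectivity is without consequence because C4 is a CH2 group. Regiochemistry is set by polarity (the nucleophilic β-carbon of the enol ether, which carries the aryl group, joins the electrophilic methylene and the alkoxy-bearing carbon joins O1), site selectivity on ring A needs no control because 10 is C2v-symmetric with the formyl group on the carbon between the two hydroxyls, and the enol ether reacts far faster than the less electron-rich chromene alkene. Molecular sieves take up the water of condensation so that 8 is not hydrolysed, and 8 is the limiting component so that capture of 12 by a second molecule of 10 is held back.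

Step 8
Reactants: 13 (2S,3R)-3-[2,2-dimethyl-5-(triisopropylsilyloxy)-2H-chromen-8-yl]-7-hydroxy-5-methoxy-2-{[(1R,2S)-2-phenylcyclohexyl]oxy}-3,4-dihydro-2H-chromene-8-carbaldehyde
Product: 14 (3R)-3-[2,2-dimethyl-5-(triisopropylsilyloxy)-2H-chromen-8-yl]-7-hydroxy-5-methoxy-3,4-dihydro-2H-chromene-8-carbaldehyde
Conditions: Et3SiH (3 equiv), BF3·OEt2 (2 equiv), CH2Cl2, −78 to −30 °C; aqueous NaHCO3
Reagents that add atoms: none
Why: Ionic hydrogenation (Lewis acid/silane reductive cleavage of a cyclic acetal), in which BF3 ionises the exocyclic C2–O bond to the chroman oxocarbenium ion and this should take hydride from Et3SiH at low temperature faster than the hydrogen-bonded, vinylogous-ester-like C8 aldehyde or the chromene alkene can react, so that C2 becomes CH2, C3 is untouched and the auxiliary alcohol 7 is recovered.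

Step 9
Reactants: 14 (3R)-3-[2,2-dimethyl-5-(triisopropylsilyloxy)-2H-chromen-8-yl]-7-hydroxy-5-methoxy-3,4-dihydro-2H-chromene-8-carbaldehyde
Product: 15 (3R)-7-hydroxy-3-(5-hydroxy-2,2-dimethyl-2H-chromen-8-yl)-5-methoxy-3,4-dihydro-2H-chromene-8-carbaldehyde
Conditions: Bu4NF, AcOH, THF, 0 °C
Reagents that add atoms: none
Why: Fluoride-mediated cleavage of the aryl silyl ether, buffered with acetic acid so that the salicylaldehyde and chromene units are not exposed to free base, should release the target without touching C3.

**Compound list**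

1 | 2,4-dihydroxybenzaldehyde | O=Cc1ccc(O)cc1O | starting material
2 | 2-hydroxy-4-(triisopropylsilyloxy)benzaldehyde | O=Cc1ccc(O[Si](C(C)C)(C(C)C)C(C)C)cc1O | intermediate
3 | 2-[(2-methylbut-3-yn-2-yl)oxy]-4-(triisopropylsilyloxy)benzaldehyde | C#CC(C)(C)Oc1cc(O[Si](C(C)C)(C(C)C)C(C)C)ccc1C=O | intermediate
4 | 2-hydroxy-3-(3-methylbuta-1,2-dien-1-yl)-4-(triisopropylsilyloxy)benzaldehyde (not isolated) | CC(C)=C=Cc1c(O[Si](C(C)C)(C(C)C)C(C)C)ccc(C=O)c1O | intermediate
5 | 2,2-dimethyl-5-(triisopropylsilyloxy)-2H-chromene-8-carbaldehyde | CC1(C)C=Cc2c(O[Si](C(C)C)(C(C)C)C(C)C)ccc(C=O)c2O1 | intermediate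
6 | 8-[(E)-2-iodoethenyl]-2,2-dimethyl-5-(triisopropylsilyloxy)-2H-chromene | CC1(C)C=Cc2c(O[Si](C(C)C)(C(C)C)C(C)C)ccc(/C=C/I)c2O1 | intermediate
7 | (1R,2S)-2-phenylcyclohexan-1-ol | O[C@@H]1CCCC[C@H]1c1ccccc1 | starting material
8 | 2,2-dimethyl-8-[(E)-2-{[(1R,2S)-2-phenylcyclohexyl]oxy}ethenyl]-5-(triisopropylsilyloxy)-2H-chromene | CC1(C)C=Cc2c(O[Si](C(C)C)(C(C)C)C(C)C)ccc(/C=C/O[C@@H]3CCCC[C@H]3c3ccccc3)c2O1 | intermediate
9 | 2,4,6-trihydroxybenzaldehyde | O=Cc1c(O)cc(O)cc1O | starting material
10 | 2,6-dihydroxy-4-methoxybenzaldehyde | COc1cc(O)c(C=O)c(O)c1 | intermediate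
11 | formaldehyde (as paraformaldehyde) | C=O | starting material
12 | 2-hydroxy-4-methoxy-5-methylidene-6-oxocyclohexa-1,3-diene-1-carbaldehyde (ortho-quinone methide, not isolated) | C=C1C(OC)=CC(O)=C(C=O)C1=O | intermediate
13 | (2S,3R)-3-[2,2-dimethyl-5-(triisopropylsilyloxy)-2H-chromen-8-yl]-7-hydroxy-5-methoxy-2-{[(1R,2S)-2-phenylcyclohexyl]oxy}-3,4-dihydro-2H-chromene-8-carbaldehyde | COc1cc(O)c(C=O)c2c1C[C@H](c1ccc(O[Si](C(C)C)(C(C)C)C(C)C)c3c1OC(C)(C)C=C3)[C@@H](O[C@@H]1CCCC[C@H]1c1ccccc1)O2 | intermediate
14 | (3R)-3-[2,2-dimethyl-5-(triisopropylsilyloxy)-2H-chromen-8-yl]-7-hydroxy-5-methoxy-3,4-dihydro-2H-chromene-8-carbaldehyde | COc1cc(O)c(C=O)c2c1C[C@H](c1ccc(O[Si](C(C)C)(C(C)C)C(C)C)c3c1OC(C)(C)C=C3)CO2 | intermediate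
15 | (3R)-7-hydroxy-3-(5-hydroxy-2,2-dimethyl-2H-chromen-8-yl)-5-methoxy-3,4-dihydro-2H-chromene-8-carbaldehyde | COc1cc(O)c(C=O)c2c1C[C@H](c1ccc(O)c3c1OC(C)(C)C=C3)CO2 | target

**Step count**

Total steps: 9. Longest linear sequence: 8 steps (steps 1–5 and 7–9, from 2,4-dihydroxybenzaldehyde).

**Steps most likely to fail**

Step 7. The quinone methide may be captured by a second molecule of 10 (methylene-bridged dimer) or react a second time at C6, the enol ether may be hydrolysed by the water of condensation, and facial selectivity may erode at 45 °C. The fallback separates quinone methide generation from the condensation. It sets out from 10 and 8 and comes back at 13. Compound 10 is treated with dimethylmethylideneammonium iodide (CH2Cl2, rt) to give the Mannich base 3-[(dimethylamino)methyl]-2,6-dihydroxy-4-methoxybenzaldehyde F1, which is isolated. F1 and 8 are then stirred with MeI in CH2Cl2 at 0 °C to rt. N-Methylation gives the quaternary salt (3-formyl-2,4-dihydroxy-6-methoxyphenyl)methyl-trimethylammonium iodide F2, which loses trimethylamine to release 12 slowly, without water and at low temperature, and 12 is trapped by 8 to give 13.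

Step 8. Hydride may be delivered to the Lewis-acid-activated C8 aldehyde or to the protonated chromene alkene, and the oxocarbenium ion may lose H3 (racemisation by way of the 4H-chromene). The fallback replaces ionic hydride delivery by radical C–S cleavage. It sets out from 13 and comes back at 14. Acetal 13 is exchanged with PhSH (1.1 equiv) and catalytic BF3·OEt2 in CH2Cl2 at −78 °C, where the thiol traps the cation at once and 7 is recovered, to give (3R)-3-[2,2-dimethyl-5-(triisopropylsilyloxy)-2H-chromen-8-yl]-7-hydroxy-5-methoxy-2-(phenylsulfanyl)-3,4-dihydro-2H-chromene-8-carbaldehyde F3 as a mixture of C2 epimers. F3 is then reduced with Bu3SnH and AIBN in toluene at 80 °C to 14.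

Step 5. C–O bond formation with the hindered secondary alkoxide may be slow, so that dehydroiodination of 6 to the arylalkyne or transfer of the silyl group to the alkoxide takes over. The fallback forms the vinyl C=C bond instead of the O–C(vinyl) bond. It sets out from 5 and 7, bypasses 6, and comes back at 8. Alcohol 7 is converted with paraformaldehyde (11) and HCl gas into (1R,2S)-2-phenylcyclohexyl chloromethyl ether F4, and PPh3 in toluene gives {[(1R,2S)-2-phenylcyclohexyl]oxymethyl}triphenylphosphonium chloride F5. The ylide from F5 and NaN(SiMe3)2 (THF, −78 °C) reacts with aldehyde 5 in a Wittig olefination to give 8 together with its Z isomer 2,2-dimethyl-8-[(Z)-2-{[(1R,2S)-2-phenylcyclohexyl]oxy}ethenyl]-5-(triisopropylsilyloxy)-2H-chromene F6. F6 is removed by chromatography on Et3N-deactivated silica; only geometrically pure 8 is taken on, because the two isomers would give opposite configurations at C3.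

**Further compounds**

F1 | step 7 | 3-[(dimethylamino)methyl]-2,6-dihydroxy-4-methoxybenzaldehyde | CN(C)Cc1c(OC)cc(O)c(C=O)c1O
F2 | step 7 | (3-formyl-2,4-dihydroxy-6-methoxyphenyl)methyl-trimethylammonium iodide | C[N+](C)(C)Cc1c(OC)cc(O)c(C=O)c1O.[I-]
F3 | step 8 | (3R)-3-[2,2-dimethyl-5-(triisopropylsilyloxy)-2H-chromen-8-yl]-7-hydroxy-5-methoxy-2-(phenylsulfanyl)-3,4-dihydro-2H-chromene-8-carbaldehyde (C2 epimers) | COc1cc(O)c(C=O)c2c1C[C@H](c1ccc(O[Si](C(C)C)(C(C)C)C(C)C)c3c1OC(C)(C)C=C3)C(Sc1ccccc1)O2
F4 | step 5 | (1R,2S)-2-phenylcyclohexyl chloromethyl ether | ClCO[C@@H]1CCCC[C@H]1c1ccccc1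
F5 | step 5 | {[(1R,2S)-2-phenylcyclohexyl]oxymethyl}triphenylphosphonium chloride | [Cl-].c1ccc(cc1)[P+](CO[C@@H]1CCCC[C@H]1c1ccccc1)(c1ccccc1)c1ccccc1
F6 | step 5 | 2,2-dimethyl-8-[(Z)-2-{[(1R,2S)-2-phenylcyclohexyl]oxy}ethenyl]-5-(triisopropylsilyloxy)-2H-chromene | CC1(C)C=Cc2c(O[Si](C(C)C)(C(C)C)C(C)C)ccc(/C=C\O[C@@H]3CCCC[C@H]3c3ccccc3)c2O1
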